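**Plan**
1. Cuts, with the cyclohexane numbered C1 = C(CH3)(OH), C2 = CH bearing the side chain, C3 = C(CH3)2, C4 = CH(OH), C5/C6 = CH2: the aryl ether O–CH2 bond; the C1–CH3 and C1–C6 bonds; the C2–C3 bond; the ester C–O between a side-chain acid and an allylic alcohol; the carboxyl carbon of that acid.
2. Enabling feature: C1 and the oxygen on C4 are 1,4-related through C2–C3, so C1, C2, C3, C4 and that oxygen are exactly the five ring atoms of a γ-lactone. With C5–C6 as a 2-iodoethyl arm on C4, C6 can reach the lactone carbonyl C1.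
3. Forward: (R)-linalool is turned into the protected side-chain acid and esterified with (S)-4-methylpent-3-en-2-ol. An Ireland–Claisen rearrangement makes C2–C3, oxidative lactonization makes the C4–O bond (temporary ring), and hydrozirconation–iodination arms C6.
4. Key event: SmI2-mediated closure of C6 onto C1 opens the lactone to the 4-oxido cyclohexanone, and a methyl nucleophile is added in the same flask. Desilylation and Mitsunobu etherification with umbelliferone finish the route.
5. Stereochemistry: the side-chain carbinol comes from (R)-linalool; C2 by chirality transfer from the (S)-allylic alcohol through a chair Claisen transition state; C4 by cis-selective lactonization relative to C2; C1 by equatorial methyl attack anti to the side chain.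

Key step: step 11

Remark: commercial (R)-(−)-linalool of high enantiomeric purity is assumed; a minor C2 epimer from the Claisen step would be a diastereomer and should be removable at the lactone stage.

**Step 1**
Reactants: 1 (R)-(−)-linalool
Product: 3 (3R)-3,7-dimethyloct-6-ene-1,3-diol, via alkylborane 2 (not isolated)
Conditions: 9-BBN (2.2 equiv), THF, 0 °C to rt; then aq. NaOH, H2O2, 0 °C
Reagents that add atoms: hydrogen peroxide, OO
Why: Anti-Markovnikov hydroboration–oxidation, in which the hindered dialkylborane should add only to the monosubstituted vinyl group (boron on the terminal carbon) and leave the trisubstituted alkene, so the carbinol stereocenter of linalool is carried over and no new one is formed.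

**Step 2**
Reactants: 3 (3R)-3,7-dimethyloct-6-ene-1,3-diol
Product: 4 (3R)-1,3-bis(tert-butyldimethylsilyloxy)-3,7-dimethyloct-6-ene
Conditions: TBSOTf (2.5 equiv), 2,6-lutidine, CH2Cl2, −78 to 0 °C
Reagents that add atoms: tert-butyldimethylsilyl trifluoromethanesulfonate, CC(C)(C)[Si](C)(C)OS(=O)(=O)C(F)(F)F
Why: Silyl ether formation with the silyl triflate should cap the primary and the hindered tertiary hydroxyl alike, removing both acidic protons before the organolithium and enolate steps.

**Step 3**
Reactants: 4 (3R)-1,3-bis(tert-butyldimethylsilyloxy)-3,7-dimethyloct-6-ene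
Product: 6 (4R)-4,6-bis(tert-butyldimethylsilyloxy)-4-methylhexan-1-ol, via aldehyde 5 (not isolated)
Conditions: O3, CH2Cl2/MeOH, −78 °C; then NaBH4, −78 °C to rt
Reagents that add atoms: ozone, [O-][O+]=O
Why: Ozonolysis with hydride work-up cleaves the single remaining alkene and reduces the aldehyde in the flask to the primary alcohol, the silyl ethers being inert to both reagents.

**Step 4**
Reactants: 6 (4R)-4,6-bis(tert-butyldimethylsilyloxy)-4-methylhexan-1-ol
Product: 7 (3R)-1,3-bis(tert-butyldimethylsilyloxy)-6-iodo-3-methylhexane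
Conditions: I2, PPh3, imidazole, CH2Cl2, 0 °C to rt
Reagents that add atoms: iodine, II
Why: Appel-type iodination, in which the phosphonium-activated primary alcohol is displaced by iodide in an SN2 step that touches no stereocenter.

**Step 5**
Reactants: 7 (3R)-1,3-bis(tert-butyldimethylsilyloxy)-6-iodo-3-methylhexane
Product: 9 (5R)-5,7-bis(tert-butyldimethylsilyloxy)-5-methylheptanoic acid, via alkyllithium 8 (not isolated)
Conditions: t-BuLi (2.1 equiv), Et2O/pentane, −78 °C; then CO2 (excess); dilute HCl to pH 3, 0 °C
Reagents that add atoms: carbon dioxide, O=C=O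
Why: Iodine–lithium exchange (the second equivalent of t-BuLi destroys the t-BuI formed) followed by carboxylation of the primary alkyllithium adds the one carbon that later becomes C1 of the cyclohexane.

**Step 6**
Reactants: 10 mesityl oxide (4-methylpent-3-en-2-one)
Product: 11 (2S)-4-methylpent-3-en-2-ol
Conditions: (R)-2-methyl-CBS-oxazaborolidine (10 mol %), catecholborane (1.5 equiv), toluene, −78 °C
Reagents that add atoms: none
Why: Corey–Bakshi–Shibata reduction, in which the ketone should bind the (R)-oxazaborolidine with the alkenyl group as the large substituent and receive hydride on the face that gives the (S)-allylic alcohol, catecholborane at low temperature avoiding hydroboration of the C=C bond.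

**Step 7**
Reactants: 9 (5R)-5,7-bis(tert-butyldimethylsilyloxy)-5-methylheptanoic acid, 11 (2S)-4-methylpent-3-en-2-ol
Product: 12 (2S)-4-methylpent-3-en-2-yl (5R)-5,7-bis(tert-butyldimethylsilyloxy)-5-methylheptanoate
Conditions: EDC·HCl, DMAP, CH2Cl2, 0 °C to rt
Reagents that add atoms: none
Why: Steglich-type carbodiimide esterification should join acid and allylic alcohol under neutral conditions, with retention at the carbinol carbon because its C–O bond is not broken.

**Step 8**
Reactants: 12 (2S)-4-methylpent-3-en-2-yl (5R)-5,7-bis(tert-butyldimethylsilyloxy)-5-methylheptanoate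
Product: 15 (2R,4E)-2-[(3R)-3,5-bis(tert-butyldimethylsilyloxy)-3-methylpentyl]-3,3-dimethylhex-4-enoic acid, via silyl ketene acetal 13 (not isolated), via trimethylsilyl ester 14 (not isolated)
Conditions: LiN(iPr)2 (1.3 equiv), THF, −78 °C; TMSCl, Et3N; −78 to 55 °C; then aq. NaOH, rt; acidify to pH 4
Reagents that add atoms: none
Why: Ireland–Claisen rearrangement, in which kinetic deprotonation in THF should give the ketene acetal with the side chain cis to the allyloxy oxygen, and the chair transition state with the carbinol methyl equatorial then transfers the (S)-configuration of the allylic carbon to the new (2R) center while forging the bond to the gem-dimethyl carbon and leaving an (E)-alkene.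

**Step 9**
Reactants: 15 (2R,4E)-2-[(3R)-3,5-bis(tert-butyldimethylsilyloxy)-3-methylpentyl]-3,3-dimethylhex-4-enoic acid
Product: 16 (3R,5S)-3-[(3R)-3,5-bis(tert-butyldimethylsilyloxy)-3-methylpentyl]-5-ethenyl-4,4-dimethyloxolan-2-one
Conditions: Pd(OAc)2 (10 mol %), NaOAc (2 equiv), O2 (1 atm), DMSO, 25–50 °C
Reagents that add atoms: none
Why: Wacker-type oxidative lactonization, in which 5-exo attack of the carboxylate on the palladium-bound (E)-alkene and beta-hydride elimination toward the methyl group should give the gamma-vinyl lactone, the new C–O center being expected cis to the C3 substituent because both groups can then lie pseudo-equatorial on the envelope that has the gem-dimethyl carbon as its flap.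

**Step 10**
Reactants: 16 (3R,5S)-3-[(3R)-3,5-bis(tert-butyldimethylsilyloxy)-3-methylpentyl]-5-ethenyl-4,4-dimethyloxolan-2-one
Product: 18 (3R,5S)-3-[(3R)-3,5-bis(tert-butyldimethylsilyloxy)-3-methylpentyl]-5-(2-iodoethyl)-4,4-dimethyloxolan-2-one, via alkylzirconocene chloride 17 (not isolated)
Conditions: Cp2Zr(H)Cl (1.5 equiv), CH2Cl2, rt; then I2, 0 °C
Reagents that add atoms: iodine, II
Why: Hydrozirconation–iodination, in which the zirconium hydride should add across the terminal vinyl group with the metal on the terminal carbon faster than it attacks the lactone, and iodine then cleaves the C–Zr bond to the primary iodide without touching either stereocenter.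

**Step 11**
Reactants: 18 (3R,5S)-3-[(3R)-3,5-bis(tert-butyldimethylsilyloxy)-3-methylpentyl]-5-(2-iodoethyl)-4,4-dimethyloxolan-2-one
Product: 21 (1S,2R,4S)-2-[(3R)-3,5-bis(tert-butyldimethylsilyloxy)-3-methylpentyl]-1,3,3-trimethylcyclohexane-1,4-diol, via alkylsamarium 19 (not isolated), via ketone samarium alkoxide 20 (not isolated)
Conditions: SmI2 (2.5 equiv), Fe(dbm)3 (3 mol %), THF (0.01 M), −30 to 0 °C; then MeMgBr (4 equiv), −78 to 0 °C; aq. NH4Cl
Reagents that add atoms: methylmagnesium bromide, C[Mg]Br
Why: Two single-electron transfers from SmI2 (iron-catalysed) should convert the primary C–I bond into alkylsamarium 19, whose carbon C6 adds to the lactone carbonyl C1 that sits 1,3 to the arm-bearing C4 on the same five-membered ring; the resulting hemiketalate is a strained 7-oxabicyclo[2.2.1]heptane and should collapse by breaking the old acyl C–O bond, which unveils the cyclohexanone and leaves the former ring oxygen as the C4 alkoxide (20). The closest known reaction type is the SmI2-promoted intramolecular nucleophilic acyl substitution of iodo esters and iodo lactones, including its sequencing with a second carbonyl addition in the same flask. The six-membered carbocycle closes in the 6-exo-trig mode with respect to the attacked C=O (5-exo-trig if counted through the ring oxygen), and the closure itself creates no stereocenter: C2 and C4 are carried over, the cis 3,5-pattern of the lactone becoming the trans relationship of side chain and C4 hydroxyl on the cyclohexane. The quaternary carbinol C1 is set in the second stage: in the chair with the C2 side chain equatorial the axial methyl on C3 blocks axial approach, so the methyl nucleophile (a weakly basic samarium/magnesium methyl species) should enter equatorially and anti to the side chain, giving CH3 trans and OH cis to it as in the target. The step needs intramolecular acyl substitution to outrun simple reduction of the C–I bond, which the five-atom reach of the arm and high dilution should secure, and it needs the epimerisable C2 center next to the new ketone to survive, which is why 20 is trapped cold in the same flask and not isolated.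

**Step 12**
Reactants: 21 (1S,2R,4S)-2-[(3R)-3,5-bis(tert-butyldimethylsilyloxy)-3-methylpentyl]-1,3,3-trimethylcyclohexane-1,4-diol
Product: 22 (1S,2R,4S)-2-[(3R)-3,5-dihydroxy-3-methylpentyl]-1,3,3-trimethylcyclohexane-1,4-diol
Conditions: HF·pyridine, THF/pyridine, 0 to 40 °C
Reagents that add atoms: none
Why: Fluoride-driven cleavage of the Si–O bonds frees the primary and the tertiary side-chain hydroxyl (the tertiary silyl ether needing the longer time), and the pyridine-buffered reagent should spare the acid-sensitive tertiary carbinols.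

**Step 13**
Reactants: 22 (1S,2R,4S)-2-[(3R)-3,5-dihydroxy-3-methylpentyl]-1,3,3-trimethylcyclohexane-1,4-diol, 23 umbelliferone
Product: 24 7-{[(3R)-5-[(1R,3S,6S)-3,6-dihydroxy-2,2,6-trimethylcyclohexyl]-3-hydroxy-3-methylpentyl]oxy}-2H-chromen-2-one (target)
Conditions: PPh3 (1.5 equiv), DIAD (1.5 equiv), THF, 0 °C to rt
Reagents that add atoms: none
Why: Mitsunobu etherification, in which only the unhindered primary alcohol should form the alkoxyphosphonium ion that the acidic 7-hydroxyl of umbelliferone displaces, while the neopentyl-type secondary and the two tertiary hydroxyls stay untouched and no stereocenter is involved.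

**Compound list**
1 | (R)-(−)-linalool, (3R)-3,7-dimethylocta-1,6-dien-3-ol | CC(C)=CCC[C@@](C)(O)C=C | starting material
2 | 9-[(3S)-3-hydroxy-3,7-dimethyloct-6-en-1-yl]-9-borabicyclo[3.3.1]nonane | CC(C)=CCC[C@@](C)(O)CCB1C2CCCC1CCC2 | intermediate (not isolated)
3 | (3R)-3,7-dimethyloct-6-ene-1,3-diol | CC(C)=CCC[C@@](C)(O)CCO | intermediate
4 | (3R)-1,3-bis(tert-butyldimethylsilyloxy)-3,7-dimethyloct-6-ene | CC(C)=CCC[C@@](C)(O[Si](C)(C)C(C)(C)C)CCO[Si](C)(C)C(C)(C)C | intermediate
5 | (4R)-4,6-bis(tert-butyldimethylsilyloxy)-4-methylhexanal | O=CCC[C@@](C)(O[Si](C)(C)C(C)(C)C)CCO[Si](C)(C)C(C)(C)C | intermediate (not isolated)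
6 | (4R)-4,6-bis(tert-butyldimethylsilyloxy)-4-methylhexan-1-ol | OCCC[C@@](C)(O[Si](C)(C)C(C)(C)C)CCO[Si](C)(C)C(C)(C)C | intermediate
7 | (3R)-1,3-bis(tert-butyldimethylsilyloxy)-6-iodo-3-methylhexane | ICCC[C@@](C)(O[Si](C)(C)C(C)(C)C)CCO[Si](C)(C)C(C)(C)C | intermediate
8 | [(4R)-4,6-bis(tert-butyldimethylsilyloxy)-4-methylhexyl]lithium | [Li]CCC[C@@](C)(O[Si](C)(C)C(C)(C)C)CCO[Si](C)(C)C(C)(C)C | intermediate (not isolated)
9 | (5R)-5,7-bis(tert-butyldimethylsilyloxy)-5-methylheptanoic acid | OC(=O)CCC[C@@](C)(O[Si](C)(C)C(C)(C)C)CCO[Si](C)(C)C(C)(C)C | intermediate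
10 | mesityl oxide (4-methylpent-3-en-2-one) | CC(=O)C=C(C)C | starting material
11 | (2S)-4-methylpent-3-en-2-ol | C[C@H](O)C=C(C)C | intermediate
12 | (2S)-4-methylpent-3-en-2-yl (5R)-5,7-bis(tert-butyldimethylsilyloxy)-5-methylheptanoate | C[C@H](OC(=O)CCC[C@@](C)(O[Si](C)(C)C(C)(C)C)CCO[Si](C)(C)C(C)(C)C)C=C(C)C | intermediate
13 | (E)-trimethylsilyl ketene acetal of 12 (side chain cis to the allyloxy oxygen) | C[C@H](O/C(O[Si](C)(C)C)=C\CC[C@@](C)(O[Si](C)(C)C(C)(C)C)CCO[Si](C)(C)C(C)(C)C)C=C(C)C | intermediate (not isolated)
14 | trimethylsilyl ester of 15 | C/C=C/C(C)(C)[C@@H](CC[C@@](C)(O[Si](C)(C)C(C)(C)C)CCO[Si](C)(C)C(C)(C)C)C(=O)O[Si](C)(C)C | intermediate (not isolated)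
15 | (2R,4E)-2-[(3R)-3,5-bis(tert-butyldimethylsilyloxy)-3-methylpentyl]-3,3-dimethylhex-4-enoic acid | C/C=C/C(C)(C)[C@@H](CC[C@@](C)(O[Si](C)(C)C(C)(C)C)CCO[Si](C)(C)C(C)(C)C)C(=O)O | intermediate
16 | (3R,5S)-3-[(3R)-3,5-bis(tert-butyldimethylsilyloxy)-3-methylpentyl]-5-ethenyl-4,4-dimethyloxolan-2-one | C=C[C@@H]1OC(=O)[C@H](CC[C@@](C)(O[Si](C)(C)C(C)(C)C)CCO[Si](C)(C)C(C)(C)C)C1(C)C | intermediate
17 | alkylzirconocene chloride: 18 with ZrCp2Cl in place of iodine | Cl[Zr](CC[C@@H]1OC(=O)[C@H](CC[C@@](C)(O[Si](C)(C)C(C)(C)C)CCO[Si](C)(C)C(C)(C)C)C1(C)C)(C1C=CC=C1)C1C=CC=C1 | intermediate (not isolated)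
18 | (3R,5S)-3-[(3R)-3,5-bis(tert-butyldimethylsilyloxy)-3-methylpentyl]-5-(2-iodoethyl)-4,4-dimethyloxolan-2-one | ICC[C@@H]1OC(=O)[C@H](CC[C@@](C)(O[Si](C)(C)C(C)(C)C)CCO[Si](C)(C)C(C)(C)C)C1(C)C | intermediate
19 | alkylsamarium diiodide: 18 with SmI2 in place of iodine | I[Sm](I)CC[C@@H]1OC(=O)[C@H](CC[C@@](C)(O[Si](C)(C)C(C)(C)C)CCO[Si](C)(C)C(C)(C)C)C1(C)C | intermediate (not isolated)
20 | diiodosamarium alkoxide of (2R,4S)-2-[(3R)-3,5-bis(tert-butyldimethylsilyloxy)-3-methylpentyl]-4-hydroxy-3,3-dimethylcyclohexan-1-one | CC1(C)[C@@H](CC[C@@](C)(O[Si](C)(C)C(C)(C)C)CCO[Si](C)(C)C(C)(C)C)C(=O)CC[C@@H]1O[Sm](I)I | intermediate (not isolated)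
21 | (1S,2R,4S)-2-[(3R)-3,5-bis(tert-butyldimethylsilyloxy)-3-methylpentyl]-1,3,3-trimethylcyclohexane-1,4-diol | CC1(C)[C@@H](CC[C@@](C)(O[Si](C)(C)C(C)(C)C)CCO[Si](C)(C)C(C)(C)C)[C@@](C)(O)CC[C@@H]1O | intermediate
22 | (1S,2R,4S)-2-[(3R)-3,5-dihydroxy-3-methylpentyl]-1,3,3-trimethylcyclohexane-1,4-diol | CC1(C)[C@@H](CC[C@@](C)(O)CCO)[C@@](C)(O)CC[C@@H]1O | intermediate
23 | umbelliferone (7-hydroxy-2H-chromen-2-one) | Oc1ccc2ccc(=O)oc2c1 | starting material
24 | 7-{[(3R)-5-[(1R,3S,6S)-3,6-dihydroxy-2,2,6-trimethylcyclohexyl]-3-hydroxy-3-methylpentyl]oxy}-2H-chromen-2-one | CC1(C)[C@@H](CC[C@@](C)(O)CCOc2ccc3ccc(=O)oc3c2)[C@@](C)(O)CC[C@@H]1O | target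

**Step count**
Total step count: 13. Longest linear sequence: 12 steps (from 1 through steps 1–5 and 7–13; step 6 is a one-step branch).

**Steps most likely to fail**

Step 11. The alkylsamarium may be lost by simple reduction of the C–I bond (protonation) or by 1,3-elimination to a cyclopropane with loss of the carboxylate. Closure may be slow because the tetrahedral intermediate is a strained oxygen-bridged bicycle with the side chain on its concave side. The unveiled ketone may epimerise at C2 before the methyl nucleophile arrives. The fallback sets out from vinyl lactone 16 and comes back to the route at tetraol 22. Aminolysis of 16 with MeNH(OMe)·HCl and AlMe3 should open the lactone to the hydroxy Weinreb amide F1, which is silylated at once (TESOTf, 2,6-lutidine) to the triethylsilyl ether F2. Hydroboration of the vinyl group with 9-BBN and iodinolysis (I2, NaOMe) should give the primary iodide F3. Iodine–lithium exchange with t-BuLi at −78 °C then forms the same ring bond by Parham-type cyclization onto the open-chain amide, through a chelated tetrahedral intermediate and without any bridged bicycle, to give the silyloxy ketone F4. MeMgBr with CeCl3 should add with the same facial preference to give the tertiary alcohol F5, and HF·pyridine removes all three silyl groups to give 22.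

Step 9. The oxypalladation may show poor facial selectivity, placing the new C–O center trans to the C3 substituent, and beta-hydride elimination may run toward the ring carbon to give an enol lactone. The fallback sets out from acid 15 and comes back at 16. N-(phenylseleno)phthalimide with a catalytic sulfonic acid in CH2Cl2, conditions under which selenolactonization is reversible so that the more stable cis-3,5 lactone can accumulate, should give the phenylselenolactone F6 by anti addition across the (E)-alkene. Oxidation with H2O2 and pyridine at 0 °C gives the selenoxide, whose syn-elimination runs away from the oxygen-bearing ring carbon and so delivers the vinyl group of 16.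

Step 10. The zirconium hydride may reduce the lactone carbonyl in competition with the alkene, or add with reversed regiochemistry and then lose the allylic C–O bond. The fallback sets out from 16 and comes back at 18. Hydroboration with 9-BBN, which leaves lactones untouched at room temperature, followed by buffered oxidation with NaBO3 should give the primary alcohol F7, which PPh3, I2 and imidazole convert into 18.

**Further compounds**
F1 | step 11 | (2R,4S)-2-[(3R)-3,5-bis(tert-butyldimethylsilyloxy)-3-methylpentyl]-4-hydroxy-N-methoxy-N,3,3-trimethylhex-5-enamide | CON(C)C(=O)[C@H](CC[C@@](C)(O[Si](C)(C)C(C)(C)C)CCO[Si](C)(C)C(C)(C)C)C(C)(C)[C@@H](O)C=C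
F2 | step 11 | triethylsilyl ether of F1 | CON(C)C(=O)[C@H](CC[C@@](C)(O[Si](C)(C)C(C)(C)C)CCO[Si](C)(C)C(C)(C)C)C(C)(C)[C@@H](O[Si](CC)(CC)CC)C=C
F3 | step 11 | (2R,4S)-2-[(3R)-3,5-bis(tert-butyldimethylsilyloxy)-3-methylpentyl]-6-iodo-N-methoxy-N,3,3-trimethyl-4-(triethylsilyloxy)hexanamide | CON(C)C(=O)[C@H](CC[C@@](C)(O[Si](C)(C)C(C)(C)C)CCO[Si](C)(C)C(C)(C)C)C(C)(C)[C@@H](O[Si](CC)(CC)CC)CCI
F4 | step 11 | (2R,4S)-2-[(3R)-3,5-bis(tert-butyldimethylsilyloxy)-3-methylpentyl]-3,3-dimethyl-4-(triethylsilyloxy)cyclohexan-1-one | CC1(C)[C@@H](CC[C@@](C)(O[Si](C)(C)C(C)(C)C)CCO[Si](C)(C)C(C)(C)C)C(=O)CC[C@@H]1O[Si](CC)(CC)CC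
F5 | step 11 | (1S,2R,4S)-2-[(3R)-3,5-bis(tert-butyldimethylsilyloxy)-3-methylpentyl]-1,3,3-trimethyl-4-(triethylsilyloxy)cyclohexan-1-ol | CC1(C)[C@@H](CC[C@@](C)(O[Si](C)(C)C(C)(C)C)CCO[Si](C)(C)C(C)(C)C)[C@@](C)(O)CC[C@@H]1O[Si](CC)(CC)CC
F6 | step 9 | (3R,5R)-3-[(3R)-3,5-bis(tert-butyldimethylsilyloxy)-3-methylpentyl]-4,4-dimethyl-5-[(1S)-1-(phenylselanyl)ethyl]oxolan-2-one | C[C@H]([Se]c1ccccc1)[C@@H]1OC(=O)[C@H](CC[C@@](C)(O[Si](C)(C)C(C)(C)C)CCO[Si](C)(C)C(C)(C)C)C1(C)C
F7 | step 10 | (3R,5S)-3-[(3R)-3,5-bis(tert-butyldimethylsilyloxy)-3-methylpentyl]-5-(2-hydroxyethyl)-4,4-dimethyloxolan-2-one | OCC[C@@H]1OC(=O)[C@H](CC[C@@](C)(O[Si](C)(C)C(C)(C)C)CCO[Si](C)(C)C(C)(C)C)C1(C)C
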